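**Retrosynthetic overview** (oxolane numbering: O1, C2 aryl, C3 CH2OH, C4 aroyl, C5)
- The C4 aryl ketone is unmasked last from a 1-arylethenyl group (alkene cleavage); the C3 CH2OH comes from a C3 formyl group.
- The C2–C3 bond is made by Lewis acid ring contraction of a (5S)-2-aryl-5-(1-arylethenyl)-4,5-dihydro-1,3-dioxepine (seven-membered enol acetal) to the 2,3-cis-3,4-trans oxolane-3-carbaldehyde. This closes the oxolane and sets C2 and C3 from the single centre C4.
- Enabling feature: C2 is a benzylic carbon on ring oxygen O1 (latent aryl-stabilised oxocarbenium ion), and the oxygen of the C3 hydroxymethyl arm lies three bonds from C2. Tying that oxygen to C2 gives the ring C2–O1–C5–C4–C3=CH–O, whose O–CH=C3 enol ether is a latent C3 enolate.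
- The dioxepine comes from an asymmetric Heck alkenylation of the achiral acetal of (Z)-butenediol and 3,4,5-trimethoxybenzaldehyde with the enol triflate of 3,4,5-trimethoxyacetophenone.
- Ring order: seven-membered acetal ring first (acetalisation), oxolane ring second (contraction of the seven-membered ring).

Key step: step 4

Assumption 1: the target is (2S,3S,4R) in the numbering above; aryl and hydroxymethyl are cis, hydroxymethyl and aroyl are trans.
Assumption 2: the sense of induction in step 3 is assigned by analogy only; the antipode of the ligand that delivers (5S)-6 is the one to be used.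

**Step 1**
Reactants: 1 (Z)-but-2-ene-1,4-diol; 2 3,4,5-trimethoxybenzaldehyde
Product: 3 2-(3,4,5-trimethoxyphenyl)-4,7-dihydro-1,3-dioxepine
Conditions: p-TsOH·H2O (2 mol%), toluene, reflux, Dean–Stark
Reagents that add atoms: none
Why: Acid-catalysed acetalisation with azeotropic removal of water, in which the cis-diol closes the seven-membered cyclic acetal readily and the product is achiral (mirror plane through C2).

**Step 2**
Reactants: 4 1-(3,4,5-trimethoxyphenyl)ethan-1-one
Product: 5 1-(3,4,5-trimethoxyphenyl)ethenyl trifluoromethanesulfonate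
Conditions: KHMDS, THF, −78 °C; then PhNTf2, −78 to 0 °C
Reagents that add atoms: N-phenylbis(trifluoromethanesulfonimide) PhNTf2, O=S(=O)(N(c1ccccc1)S(=O)(=O)C(F)(F)F)C(F)(F)F
Why: Enol triflate formation by O-sulfonylation of the potassium enolate of a methyl ketone, for which only one enolate is possible.

**Step 3**
Reactants: 3 2-(3,4,5-trimethoxyphenyl)-4,7-dihydro-1,3-dioxepine; 5 1-(3,4,5-trimethoxyphenyl)ethenyl trifluoromethanesulfonate
Product: 6 (5S)-2-(3,4,5-trimethoxyphenyl)-5-[1-(3,4,5-trimethoxyphenyl)ethenyl]-4,5-dihydro-1,3-dioxepine (both C2 epimers)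
Conditions: Pd2(dba)3 (3 mol%), (R)-t-Bu-PHOX (7 mol%), i-Pr2NEt (2 equiv), 3 (3 equiv, excess recovered), THF, 65 °C
Reagents that add atoms: none
Why: Enantioselective intermolecular Heck alkenylation of a 4,7-dihydro-1,3-dioxepine by the cationic (triflate) pathway, in which syn carbopalladation places the alkenyl group on C5, syn β-hydride elimination is possible only toward C7 and so gives the enol ether, and the P,N ligand on palladium selects between the enantiotopic alkene carbons to set C5 while releasing the product before the palladium hydride can move the double bond.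

**Step 4**
Reactants: 6 (5S)-2-(3,4,5-trimethoxyphenyl)-5-[1-(3,4,5-trimethoxyphenyl)ethenyl]-4,5-dihydro-1,3-dioxepine
Product: 8 (2S,3R,4S)-2-(3,4,5-trimethoxyphenyl)-4-[1-(3,4,5-trimethoxyphenyl)ethenyl]oxolane-3-carbaldehyde, via ring-opened oxocarbenium enolate 7 (not isolated)
Conditions: Me3SiOTf (10 mol%), 2,6-di-tert-butyl-4-methylpyridine (10 mol%), CH2Cl2, −78 °C; Et3N quench at −78 °C
Reagents that add atoms: none
Why: The silyl triflate ionises the acetal at the C2–O1 bond (O1 is the enol ether oxygen and the better leaving group; the cation is stabilised by O3 and the aryl ring) to give the (E)-oxocarbenium ion tethered to the (Z)-enolate 7, held in the flask as its silyl enol ether, and the enolate carbon then adds to C2 in an intramolecular Mukaiyama aldol-type step that releases the silyl group again. The closest known reaction type is the Lewis acid-induced ring contraction of 2-aryl-4,5-dihydro-1,3-dioxepines to oxolane-3-carbaldehydes, a vinyl acetal rearrangement of the Petasis–Ferrier family (formal 1,3-shift of the acetal carbon from oxygen to carbon). The oxolane closes in a 5-(enolexo)-endo-trig mode while the seven-membered ring opens, a net contraction from seven to five ring atoms. The new C3 centre is controlled by the existing centre (old C5, new C4): allylic 1,3-strain in the ring-derived (Z)-enol ether keeps its C–H bond eclipsed with the enol double bond, so the tethered cation should reach C3 from the face that leaves formyl trans to the 1-arylethenyl group; the new C2 centre is controlled kinetically by the compact synclinal transition state of the (E)-oxocarbenium ion, which should place aryl and formyl cis. The step needs kinetic control, because the 2,3-trans aldehyde is the product of re-ionisation and C3 is enolisable, and it needs the enol ether to outrun the 1-arylethenyl group in capturing the cation; the substrate secures this through the ring-enforced (Z)-enol ether, the single directing stereocentre and the much higher nucleophilicity of the enol ether in a five-membered closure, supported by catalytic promoter at −78 °C, a hindered base that removes triflic acid and a cold amine quench. Because C2 is planar in 7, both C2 epimers of 6 should converge on the same aldehyde.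

**Step 5**
Reactants: 8 (2S,3R,4S)-2-(3,4,5-trimethoxyphenyl)-4-[1-(3,4,5-trimethoxyphenyl)ethenyl]oxolane-3-carbaldehyde (crude, used at once)
Product: 9 [(2S,3S,4S)-2-(3,4,5-trimethoxyphenyl)-4-[1-(3,4,5-trimethoxyphenyl)ethenyl]oxolan-3-yl]methanol
Conditions: NaBH4, MeOH/CH2Cl2 (1:1), −40 to 0 °C
Reagents that add atoms: none
Why: Borohydride reduction of the aldehyde at low temperature should outpace enolisation at C3 and so fix the cis C2/C3 relationship, with no new stereocentre formed (the C3 descriptor changes from R to S only through the change in priorities).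

**Step 6**
Reactants: 9 [(2S,3S,4S)-2-(3,4,5-trimethoxyphenyl)-4-[1-(3,4,5-trimethoxyphenyl)ethenyl]oxolan-3-yl]methanol
Product: 10 (3,4,5-trimethoxyphenyl)[(3R,4S,5S)-4-(hydroxymethyl)-5-(3,4,5-trimethoxyphenyl)oxolan-3-yl]methanone (target)
Conditions: OsO4 (2 mol%), NaIO4 (4 equiv), 2,6-lutidine (2 equiv), 1,4-dioxane/H2O (3:1), rt
Reagents that add atoms: osmium tetroxide OsO4, O=[Os](=O)(=O)=O; sodium periodate NaIO4, [Na+].[O-]I(=O)(=O)=O
Why: Lemieux–Johnson oxidative cleavage (dihydroxylation, then periodate glycol cleavage) of the 1,1-disubstituted alkene should give the aryl ketone and formaldehyde under buffered conditions that spare the primary alcohol, the arenes and the ketone α-centre, which already has the more stable trans arrangement (its descriptor changes from S to R only through the change in priorities).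

**Compound list**
1 | (Z)-but-2-ene-1,4-diol | OC/C=C\CO | starting material
2 | 3,4,5-trimethoxybenzaldehyde | COc1cc(C=O)cc(OC)c1OC | starting material
3 | 2-(3,4,5-trimethoxyphenyl)-4,7-dihydro-1,3-dioxepine | COc1cc(C2OC/C=C\CO2)cc(OC)c1OC | intermediate
4 | 1-(3,4,5-trimethoxyphenyl)ethan-1-one | CC(=O)c1cc(OC)c(OC)c(OC)c1 | starting material
5 | 1-(3,4,5-trimethoxyphenyl)ethenyl trifluoromethanesulfonate | C=C(OS(=O)(=O)C(F)(F)F)c1cc(OC)c(OC)c(OC)c1 | intermediate
6 | (5S)-2-(3,4,5-trimethoxyphenyl)-5-[1-(3,4,5-trimethoxyphenyl)ethenyl]-4,5-dihydro-1,3-dioxepine (C2 epimers) | C=C(c1cc(OC)c(OC)c(OC)c1)[C@H]2COC(c3cc(OC)c(OC)c(OC)c3)OC=C2 | intermediate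
7 | ring-opened (S)-configured (E)-oxocarbenium (Z)-enolate zwitterion (present as its Me3Si enol ether and triflate ion pair) | C=C(c1cc(OC)c(OC)c(OC)c1)[C@@H](C/[O+]=C/c1cc(OC)c(OC)c(OC)c1)/C=C\[O-] | intermediate (not isolated)
8 | (2S,3R,4S)-2-(3,4,5-trimethoxyphenyl)-4-[1-(3,4,5-trimethoxyphenyl)ethenyl]oxolane-3-carbaldehyde | C=C(c1cc(OC)c(OC)c(OC)c1)[C@H]2CO[C@H](c3cc(OC)c(OC)c(OC)c3)[C@@H]2C=O | intermediate
9 | [(2S,3S,4S)-2-(3,4,5-trimethoxyphenyl)-4-[1-(3,4,5-trimethoxyphenyl)ethenyl]oxolan-3-yl]methanol | C=C(c1cc(OC)c(OC)c(OC)c1)[C@H]2CO[C@H](c3cc(OC)c(OC)c(OC)c3)[C@@H]2CO | intermediate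
10 | (3,4,5-trimethoxyphenyl)[(3R,4S,5S)-4-(hydroxymethyl)-5-(3,4,5-trimethoxyphenyl)oxolan-3-yl]methanone | COc1cc(C(=O)[C@H]2CO[C@H](c3cc(OC)c(OC)c(OC)c3)[C@@H]2CO)cc(OC)c1OC | target

**Step count**
Total step count: 6. Longest linear sequence: 5 steps (step 1 or step 2, then steps 3, 4, 5, 6).

**Steps most likely to fail**

1. Step 4. The oxocarbenium ion may be captured by the electron-rich 1-arylethenyl group (six-membered Prins closure), or that styrene may be protonated and oligomerised by traces of triflic acid, in competition with closure by the enol ether. Fallback: the future ketone is carried through the ring contraction as an electron-poor β-aryl acrylate instead of a styrene. The fallback sets out from 3 and comes back at 10.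
   - Purchased ethyl 3-oxo-3-(3,4,5-trimethoxyphenyl)propanoate F1 is converted (Tf2O, aqueous LiOH, toluene, 5 °C) into ethyl (2Z)-3-(3,4,5-trimethoxyphenyl)-3-(trifluoromethanesulfonyloxy)prop-2-enoate F2.
   - Heck coupling of F2 with 3 under the conditions of step 3 should give ethyl (2E)-3-[(5S)-2-(3,4,5-trimethoxyphenyl)-4,5-dihydro-1,3-dioxepin-5-yl]-3-(3,4,5-trimethoxyphenyl)prop-2-enoate F3.
   - Ring contraction as in step 4, where the acrylate cannot compete for the cation, should give ethyl (2E)-3-[(3S,4R,5S)-4-formyl-5-(3,4,5-trimethoxyphenyl)oxolan-3-yl]-3-(3,4,5-trimethoxyphenyl)prop-2-enoate F4.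
   - NaBH4 as in step 5 should give ethyl (2E)-3-[(3S,4S,5S)-4-(hydroxymethyl)-5-(3,4,5-trimethoxyphenyl)oxolan-3-yl]-3-(3,4,5-trimethoxyphenyl)prop-2-enoate F5.
   - Ozonolysis of the acrylate (O3 to an indicator end point, CH2Cl2/MeOH, −78 °C; then Me2S) unveils the ketone and returns to 10.

2. Step 3. Enantiofacial discrimination may be insufficient with the 2-aryl-substituted ring and the bulky alkenyl partner, or palladium hydride re-addition may move the ring double bond into conjugation and erase C5. Fallback: racemic coupling and resolution at the configurationally robust alcohol. The fallback sets out from 3 and 5 and comes back at 9.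
   - Coupling with an achiral ligand (Pd(OAc)2, 2-[2-(diphenylphosphino)phenyl]-4,4-dimethyl-4,5-dihydrooxazole, i-Pr2NEt, THF, 65 °C) gives 6 together with its (5R)-configured mirror-image series, (5R)-2-(3,4,5-trimethoxyphenyl)-5-[1-(3,4,5-trimethoxyphenyl)ethenyl]-4,5-dihydro-1,3-dioxepine F6.
   - Steps 4 and 5, run unchanged, give 8 with (2R,3S,4R)-2-(3,4,5-trimethoxyphenyl)-4-[1-(3,4,5-trimethoxyphenyl)ethenyl]oxolane-3-carbaldehyde F7, and then 9 with [(2R,3R,4R)-2-(3,4,5-trimethoxyphenyl)-4-[1-(3,4,5-trimethoxyphenyl)ethenyl]oxolan-3-yl]methanol F8.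
   - Esterification of the racemic alcohol with (S)-2-methoxy-2-phenylacetic acid (EDC, DMAP, CH2Cl2, 0 °C) gives the diastereomers [(2S,3S,4S)-2-(3,4,5-trimethoxyphenyl)-4-[1-(3,4,5-trimethoxyphenyl)ethenyl]oxolan-3-yl]methyl (2S)-2-methoxy-2-phenylacetate F9 and [(2R,3R,4R)-2-(3,4,5-trimethoxyphenyl)-4-[1-(3,4,5-trimethoxyphenyl)ethenyl]oxolan-3-yl]methyl (2S)-2-methoxy-2-phenylacetate F10.
   - These are separated by chromatography or crystallisation; methanolysis of F9 (K2CO3, MeOH) returns 9.

3. Step 2. The electron-rich α-aryl enol triflate may ionise or hydrolyse on silica or on storage, or eliminate to the arylalkyne with excess base. Fallback: an alkenyl iodide made by hydrazone iodination replaces the triflate. The fallback sets out from 4 and comes back at 6.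
   - 4 with hydrazine hydrate (EtOH, reflux) gives [1-(3,4,5-trimethoxyphenyl)ethylidene]hydrazine F11.
   - Iodine and tetramethylguanidine (Et2O, 0 °C) convert F11 into 5-(1-iodoethenyl)-1,2,3-trimethoxybenzene F12.
   - F12 is coupled with 3 under halide-abstracting Heck conditions (Pd2(dba)3, (R)-t-Bu-PHOX, Ag3PO4, THF, 65 °C) to give 6.

**Further compounds**
F1 | step 4 | ethyl 3-oxo-3-(3,4,5-trimethoxyphenyl)propanoate | CCOC(=O)CC(=O)c1cc(OC)c(OC)c(OC)c1
F2 | step 4 | ethyl (2Z)-3-(3,4,5-trimethoxyphenyl)-3-(trifluoromethanesulfonyloxy)prop-2-enoate | CCOC(=O)/C=C(\OS(=O)(=O)C(F)(F)F)c1cc(OC)c(OC)c(OC)c1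
F3 | step 4 | ethyl (2E)-3-[(5S)-2-(3,4,5-trimethoxyphenyl)-4,5-dihydro-1,3-dioxepin-5-yl]-3-(3,4,5-trimethoxyphenyl)prop-2-enoate | CCOC(=O)/C=C(/c1cc(OC)c(OC)c(OC)c1)[C@H]2COC(c3cc(OC)c(OC)c(OC)c3)OC=C2
F4 | step 4 | ethyl (2E)-3-[(3S,4R,5S)-4-formyl-5-(3,4,5-trimethoxyphenyl)oxolan-3-yl]-3-(3,4,5-trimethoxyphenyl)prop-2-enoate | CCOC(=O)/C=C(/c1cc(OC)c(OC)c(OC)c1)[C@H]2CO[C@H](c3cc(OC)c(OC)c(OC)c3)[C@@H]2C=O
F5 | step 4 | ethyl (2E)-3-[(3S,4S,5S)-4-(hydroxymethyl)-5-(3,4,5-trimethoxyphenyl)oxolan-3-yl]-3-(3,4,5-trimethoxyphenyl)prop-2-enoate | CCOC(=O)/C=C(/c1cc(OC)c(OC)c(OC)c1)[C@H]2CO[C@H](c3cc(OC)c(OC)c(OC)c3)[C@@H]2CO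
F6 | step 3 | (5R)-2-(3,4,5-trimethoxyphenyl)-5-[1-(3,4,5-trimethoxyphenyl)ethenyl]-4,5-dihydro-1,3-dioxepine (C2 epimers) | C=C(c1cc(OC)c(OC)c(OC)c1)[C@@H]2COC(c3cc(OC)c(OC)c(OC)c3)OC=C2
F7 | step 3 | (2R,3S,4R)-2-(3,4,5-trimethoxyphenyl)-4-[1-(3,4,5-trimethoxyphenyl)ethenyl]oxolane-3-carbaldehyde | C=C(c1cc(OC)c(OC)c(OC)c1)[C@@H]2CO[C@@H](c3cc(OC)c(OC)c(OC)c3)[C@H]2C=O
F8 | step 3 | [(2R,3R,4R)-2-(3,4,5-trimethoxyphenyl)-4-[1-(3,4,5-trimethoxyphenyl)ethenyl]oxolan-3-yl]methanol | C=C(c1cc(OC)c(OC)c(OC)c1)[C@@H]2CO[C@@H](c3cc(OC)c(OC)c(OC)c3)[C@H]2CO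
F9 | step 3 | [(2S,3S,4S)-2-(3,4,5-trimethoxyphenyl)-4-[1-(3,4,5-trimethoxyphenyl)ethenyl]oxolan-3-yl]methyl (2S)-2-methoxy-2-phenylacetate | C=C(c1cc(OC)c(OC)c(OC)c1)[C@H]2CO[C@H](c3cc(OC)c(OC)c(OC)c3)[C@@H]2COC(=O)[C@@H](OC)c4ccccc4
F10 | step 3 | [(2R,3R,4R)-2-(3,4,5-trimethoxyphenyl)-4-[1-(3,4,5-trimethoxyphenyl)ethenyl]oxolan-3-yl]methyl (2S)-2-methoxy-2-phenylacetate | C=C(c1cc(OC)c(OC)c(OC)c1)[C@@H]2CO[C@@H](c3cc(OC)c(OC)c(OC)c3)[C@H]2COC(=O)[C@@H](OC)c4ccccc4
F11 | step 2 | [1-(3,4,5-trimethoxyphenyl)ethylidene]hydrazine | CC(=NN)c1cc(OC)c(OC)c(OC)c1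
F12 | step 2 | 5-(1-iodoethenyl)-1,2,3-trimethoxybenzene | C=C(I)c1cc(OC)c(OC)c(OC)c1
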